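**Retrosynthetic overview**
1. Target 25 ⇐ diol 22 (both angelates last) ⇐ epoxy ketone 21 ⇐ allylic alcohol 19 (OH-directed epoxidation puts the oxirane cis to the side chain) ⇐ enone 18.
2. Enone 18 ⇐ one-carbon ring expansion of cyclopentanone 10: a β-oxido carbenoid 1,2-shift inserts the C–CH3 unit between C=O and the unsubstituted α-carbon, then enolate dehydrogenation.
3. 10 ⇐ ethynyl ketone 7 + 4-methylpent-3-enal 9 (C7–C8 bond and the side-chain carbinol centre by a branch-selective Ni reductive coupling).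
4. 7 ⇐ cyclopent-2-enone 1 + ethynyltrimethylsilane 2 (asymmetric conjugate alkynylation, enolate silylation, Rubottom oxidation).
5. Ring order: the five-membered carbocycle is bought, expanded to the six-membered ring in step 6, and the oxirane is closed last (step 8).

Abbreviations: TBS = tert-butyldimethylsilyl, TES = triethylsilyl, TMS = trimethylsilyl; "side chain" = (3S)-6-methyl-3-(OR)hepta-1,5-dien-2-yl.
Assumption: for the chiral ligands of steps 1 and 4, the antipode used is the one found by screening to give the configuration drawn. L* (step 4) = trans-1,3-bis[2,6-bis(diphenylmethyl)-4-methylphenyl]-4,5-diphenylimidazolidin-2-ylidene, generated from its HBF4 salt with catalytic KOt-Bu.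

**Route**

Step 1
Reactants: 1 cyclopent-2-en-1-one; 2 ethynyltrimethylsilane
Product: 5 (R)-tert-butyldimethyl({3-[(trimethylsilyl)ethynyl]cyclopent-1-en-1-yl}oxy)silane, via alkynylalane 3 (not isolated), via aluminium enolate 4 (not isolated)
Conditions: 2, AlMe3, Et3N (10 mol %), toluene, rt; then 1, Ni(acac)2 (5 mol %)/chiral cyano-bis(oxazoline) (6 mol %), t-BuOMe, 0 °C; then TBSOTf, −40 → 0 °C
Reagents that add atoms: tert-butyldimethylsilyl trifluoromethanesulfonate CC(C)(C)[Si](C)(C)OS(=O)(=O)C(F)(F)F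
Why: Ni-catalysed enantioselective conjugate alkynylation (1,4-addition of an alkynylalane) in which the chiral bis(oxazoline)–Ni complex selects the enone face to set C3 as R, and O-silylation of the aluminium enolate fixes the enol ether on the C2 side.

Step 2
Reactants: 5 (R)-tert-butyldimethyl({3-[(trimethylsilyl)ethynyl]cyclopent-1-en-1-yl}oxy)silane
Product: 7 (2S,3S)-2-(TBSO)-3-ethynylcyclopentan-1-one, via TMS-alkynyl siloxy ketone 6 (not isolated)
Conditions: m-CPBA, hexane/CH2Cl2, −15 °C → rt; then AgNO3 (10 mol %), MeOH/H2O/CH2Cl2, rt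
Reagents that add atoms: m-chloroperoxybenzoic acid OOC(=O)c1cccc(Cl)c1
Why: Rubottom oxidation, in which m-CPBA epoxidises the enol ether anti to the C3 alkynyl group and 1,4-silyl migration gives the trans α-siloxy ketone (C2 S); base-free Ag(I)-catalysed protodesilylation then frees the alkyne without epimerising or transposing the α-siloxy ketone.

Step 3
Reactants: 8 4-methylpent-3-en-1-ol
Product: 9 4-methylpent-3-enal
Conditions: Dess–Martin periodinane, CH2Cl2, 0 °C; used at once as a cold solution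
Reagents that add atoms: none
Why: Dess–Martin oxidation under neutral conditions gives the β,γ-unsaturated aldehyde without isomerisation into conjugation.

Step 4
Reactants: 7 (2S,3S)-2-(TBSO)-3-ethynylcyclopentan-1-one; 9 4-methylpent-3-enal
Product: 10 (2S,3S)-2-(TBSO)-3-[(3S)-6-methyl-3-(TESO)hepta-1,5-dien-2-yl]cyclopentan-1-one
Conditions: Ni(cod)2 (10 mol %), L* (12 mol %), Et3SiH (2 equiv), THF, rt, slow addition of 9
Reagents that add atoms: triethylsilane CC[SiH](CC)CC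
Why: Proposed new method: a Ni(0) complex of a very bulky C2-symmetric chiral NHC couples a terminal alkyne with an enolisable aliphatic aldehyde branch-selectively and under catalyst control; oxidative cyclisation gives an oxanickelacyclopentene in which the large N-aryl groups push the ring-bearing alkyne carbon away from nickel so the C–C bond forms at the internal carbon (1,1-disubstituted alkene), the chiral backbone selects the aldehyde face (carbinol centre S), and σ-bond metathesis with Et3SiH followed by C–H reductive elimination releases the TES ether; the closest known reaction type is the Ni(0)–NHC aldehyde–alkyne reductive coupling, where bulky achiral NHCs give this regiochemistry as racemate and chiral NHCs give enantiocontrol only with internal alkynes.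

Step 5
Reactants: 10 (2S,3S)-2-(TBSO)-3-[(3S)-6-methyl-3-(TESO)hepta-1,5-dien-2-yl]cyclopentan-1-one; 11 1,1-dibromoethane
Product: 13 (2S,3S)-1-(1,1-dibromoethyl)-2-(TBSO)-3-[(3S)-6-methyl-3-(TESO)hepta-1,5-dien-2-yl]cyclopentan-1-ol (C1 epimers), via 1,1-dibromo-1-lithioethane 12 (not isolated)
Conditions: 11, LDA, THF/Et2O, −100 °C; then 10, −100 → −78 °C; then H2O
Reagents that add atoms: none
Why: 1,2-addition of a lithium carbenoid (1,1-dibromoalkyllithium) to the ketone at −100 °C outruns enolisation, and the new carbinol configuration is irrelevant because this carbon becomes the carbonyl carbon.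

Step 6
Reactants: 13 (2S,3S)-1-(1,1-dibromoethyl)-2-(TBSO)-3-[(3S)-6-methyl-3-(TESO)hepta-1,5-dien-2-yl]cyclopentan-1-ol
Product: 18 (5S,6S)-6-(TBSO)-2-methyl-5-[(3S)-6-methyl-3-(TESO)hepta-1,5-dien-2-yl]cyclohex-2-en-1-one, via lithium alkoxide 14 (not isolated), via β-oxido carbenoid 15 (not isolated), via lithium enolate 16 (not isolated), via α-sulfilimine ketone 17 (not isolated)
Conditions: n-BuLi (2.1 equiv), THF, −95 → −20 °C; then PhS(Cl)=N-t-Bu, −78 °C → rt
Reagents that add atoms: none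
Why: Nozaki–Yamamoto β-oxido carbenoid ring expansion (1,2-alkyl shift of Tiffeneau–Demjanov type), in which the unsubstituted C5–C1 bond migrates in preference to the inductively deactivated, hindered C2(OTBS)–C1 bond with loss of bromide to give the regiodefined tetrasubstituted enolate, which Mukaiyama dehydrogenation (sulfinimidoyl chloride, syn-elimination) turns into the endocyclic enone; no stereocentre is touched.

Step 7
Reactants: 18 (5S,6S)-6-(TBSO)-2-methyl-5-[(3S)-6-methyl-3-(TESO)hepta-1,5-dien-2-yl]cyclohex-2-en-1-one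
Product: 19 (1S,5S,6S)-6-(TBSO)-2-methyl-5-[(3S)-6-methyl-3-(TESO)hepta-1,5-dien-2-yl]cyclohex-2-en-1-ol
Conditions: NaBH4, CeCl3·7H2O, MeOH, −78 °C
Reagents that add atoms: none
Why: Luche reduction, in which 1,2-selective axial hydride delivery to the half-chair enone (C6-OTBS and C5 side chain equatorial) gives the equatorial 1S alcohol, trans to OTBS and cis to the side chain.

Step 8
Reactants: 19 (1S,5S,6S)-6-(TBSO)-2-methyl-5-[(3S)-6-methyl-3-(TESO)hepta-1,5-dien-2-yl]cyclohex-2-en-1-ol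
Product: 20 (1R,2R,3S,4S,6S)-3-(TBSO)-1-methyl-4-[(3S)-6-methyl-3-(TESO)hepta-1,5-dien-2-yl]-7-oxabicyclo[4.1.0]heptan-2-ol
Conditions: VO(acac)2 (5 mol %), t-BuOOH, CH2Cl2, 0 °C
Reagents that add atoms: tert-butyl hydroperoxide CC(C)(C)OO
Why: Vanadium-catalysed hydroxyl-directed epoxidation delivers oxygen syn to the allylic OH, so the oxirane ends up cis to the side chain (the face that direct alkaline peroxide epoxidation of the enone would not give), and the other alkenes have no free directing hydroxyl.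

Step 9
Reactants: 20 (1R,2R,3S,4S,6S)-3-(TBSO)-1-methyl-4-[(3S)-6-methyl-3-(TESO)hepta-1,5-dien-2-yl]-7-oxabicyclo[4.1.0]heptan-2-ol
Product: 21 (1S,3S,4S,6S)-3-(TBSO)-1-methyl-4-[(3S)-6-methyl-3-(TESO)hepta-1,5-dien-2-yl]-7-oxabicyclo[4.1.0]heptan-2-one
Conditions: TPAP (5 mol %), NMO, 4 Å MS, CH2Cl2, rt
Reagents that add atoms: none
Why: Ley–Griffith oxidation converts the secondary epoxy alcohol to the α,β-epoxy ketone under near-neutral conditions that leave the oxirane, silyl ethers, alkenes and the C3 centre intact.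

Step 10
Reactants: 21 (1S,3S,4S,6S)-3-(TBSO)-1-methyl-4-[(3S)-6-methyl-3-(TESO)hepta-1,5-dien-2-yl]-7-oxabicyclo[4.1.0]heptan-2-one
Product: 22 (1S,3S,4S,6S)-3-hydroxy-4-[(3S)-3-hydroxy-6-methylhepta-1,5-dien-2-yl]-1-methyl-7-oxabicyclo[4.1.0]heptan-2-one
Conditions: HF·pyridine, pyridine, THF, 0 °C → rt
Reagents that add atoms: none
Why: Pyridine-buffered fluoride desilylation removes TES and TBS without base-induced epimerisation of the α-hydroxy ketone or acid opening of the electron-poor epoxy ketone.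

Step 11
Reactants: 22 (1S,3S,4S,6S)-3-hydroxy-4-[(3S)-3-hydroxy-6-methylhepta-1,5-dien-2-yl]-1-methyl-7-oxabicyclo[4.1.0]heptan-2-one; 23 angelic acid [(2Z)-2-methylbut-2-enoic acid]
Product: 25 (1S,3S,4S,6S)-1-methyl-4-[(3S)-6-methyl-3-{[(2Z)-2-methylbut-2-enoyl]oxy}hepta-1,5-dien-2-yl]-2-oxo-7-oxabicyclo[4.1.0]heptan-3-yl (2Z)-2-methylbut-2-enoate, via mixed anhydride 24 (not isolated)
Conditions: 23 (3 equiv), 2,4,6-trichlorobenzoyl chloride, Et3N, toluene, rt; then 22, toluene, 80 °C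
Reagents that add atoms: none
Why: Yamaguchi-type mixed-anhydride esterification run without DMAP acylates both secondary hydroxyls with retention and avoids the Z→E isomerisation of angelate to tiglate that nucleophilic catalysts cause.

**Compound list**
1 | cyclopent-2-en-1-one | O=C1C=CCC1 | starting material
2 | ethynyltrimethylsilane | C#C[Si](C)(C)C | starting material
3 | dimethyl[(trimethylsilyl)ethynyl]alane | C[Al](C)C#C[Si](C)(C)C | intermediate (not isolated)
4 | dimethylaluminium (R)-3-[(trimethylsilyl)ethynyl]cyclopent-1-en-1-olate | C[Si](C)(C)C#C[C@@H]1CCC(O[Al](C)C)=C1 | intermediate (not isolated)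
5 | (R)-tert-butyldimethyl({3-[(trimethylsilyl)ethynyl]cyclopent-1-en-1-yl}oxy)silane | C[Si](C)(C)C#C[C@@H]1CCC(O[Si](C)(C)C(C)(C)C)=C1 | intermediate
6 | (2S,3S)-2-(TBSO)-3-[(trimethylsilyl)ethynyl]cyclopentan-1-one | C[Si](C)(C)C#C[C@@H]1CCC(=O)[C@H]1O[Si](C)(C)C(C)(C)C | intermediate (not isolated)
7 | (2S,3S)-2-(TBSO)-3-ethynylcyclopentan-1-one | C#C[C@@H]1CCC(=O)[C@H]1O[Si](C)(C)C(C)(C)C | intermediate
8 | 4-methylpent-3-en-1-ol | CC(C)=CCCO | starting material
9 | 4-methylpent-3-enal | CC(C)=CCC=O | intermediate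
10 | (2S,3S)-2-(TBSO)-3-[(3S)-6-methyl-3-(TESO)hepta-1,5-dien-2-yl]cyclopentan-1-one | C=C([C@H](CC=C(C)C)O[Si](CC)(CC)CC)[C@@H]1CCC(=O)[C@H]1O[Si](C)(C)C(C)(C)C | intermediate
11 | 1,1-dibromoethane | CC(Br)Br | starting material
12 | 1,1-dibromo-1-lithioethane | [Li]C(C)(Br)Br | intermediate (not isolated)
13 | (2S,3S)-1-(1,1-dibromoethyl)-2-(TBSO)-3-[(3S)-6-methyl-3-(TESO)hepta-1,5-dien-2-yl]cyclopentan-1-ol, C1 epimers | C=C([C@H](CC=C(C)C)O[Si](CC)(CC)CC)[C@@H]1CCC(O)(C(C)(Br)Br)[C@H]1O[Si](C)(C)C(C)(C)C | intermediate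
14 | lithium alkoxide of 13 | C=C([C@H](CC=C(C)C)O[Si](CC)(CC)CC)[C@@H]1CCC(O[Li])(C(C)(Br)Br)[C@H]1O[Si](C)(C)C(C)(C)C | intermediate (not isolated)
15 | β-oxido carbenoid: lithium (2S,3S)-1-(1-bromo-1-lithioethyl)-2-(TBSO)-3-[side chain, R = TES]cyclopentan-1-olate | C=C([C@H](CC=C(C)C)O[Si](CC)(CC)CC)[C@@H]1CCC(O[Li])(C(C)([Li])Br)[C@H]1O[Si](C)(C)C(C)(C)C | intermediate (not isolated)
16 | lithium (5S,6S)-6-(TBSO)-2-methyl-5-[side chain, R = TES]cyclohex-1-en-1-olate | C=C([C@H](CC=C(C)C)O[Si](CC)(CC)CC)[C@@H]1CCC(C)=C(O[Li])[C@H]1O[Si](C)(C)C(C)(C)C | intermediate (not isolated)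
17 | (5S,6S)-2-(N-tert-butyl-S-phenylsulfinimidoyl)-6-(TBSO)-2-methyl-5-[side chain, R = TES]cyclohexan-1-one, C2/S epimers | C=C([C@H](CC=C(C)C)O[Si](CC)(CC)CC)[C@@H]1CCC(C)(S(=NC(C)(C)C)c2ccccc2)C(=O)[C@H]1O[Si](C)(C)C(C)(C)C | intermediate (not isolated)
18 | (5S,6S)-6-(TBSO)-2-methyl-5-[(3S)-6-methyl-3-(TESO)hepta-1,5-dien-2-yl]cyclohex-2-en-1-one | C=C([C@H](CC=C(C)C)O[Si](CC)(CC)CC)[C@@H]1CC=C(C)C(=O)[C@H]1O[Si](C)(C)C(C)(C)C | intermediate
19 | (1S,5S,6S)-6-(TBSO)-2-methyl-5-[(3S)-6-methyl-3-(TESO)hepta-1,5-dien-2-yl]cyclohex-2-en-1-ol | C=C([C@H](CC=C(C)C)O[Si](CC)(CC)CC)[C@@H]1CC=C(C)[C@H](O)[C@H]1O[Si](C)(C)C(C)(C)C | intermediate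
20 | (1R,2R,3S,4S,6S)-3-(TBSO)-1-methyl-4-[(3S)-6-methyl-3-(TESO)hepta-1,5-dien-2-yl]-7-oxabicyclo[4.1.0]heptan-2-ol | C=C([C@H](CC=C(C)C)O[Si](CC)(CC)CC)[C@@H]1C[C@@H]2O[C@]2(C)[C@H](O)[C@H]1O[Si](C)(C)C(C)(C)C | intermediate
21 | (1S,3S,4S,6S)-3-(TBSO)-1-methyl-4-[(3S)-6-methyl-3-(TESO)hepta-1,5-dien-2-yl]-7-oxabicyclo[4.1.0]heptan-2-one | C=C([C@H](CC=C(C)C)O[Si](CC)(CC)CC)[C@@H]1C[C@@H]2O[C@]2(C)C(=O)[C@H]1O[Si](C)(C)C(C)(C)C | intermediate
22 | (1S,3S,4S,6S)-3-hydroxy-4-[(3S)-3-hydroxy-6-methylhepta-1,5-dien-2-yl]-1-methyl-7-oxabicyclo[4.1.0]heptan-2-one | C=C([C@H](CC=C(C)C)O)[C@@H]1C[C@@H]2O[C@]2(C)C(=O)[C@H]1O | intermediate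
23 | angelic acid, (2Z)-2-methylbut-2-enoic acid | C/C=C(/C)C(=O)O | starting material
24 | (2Z)-2-methylbut-2-enoic 2,4,6-trichlorobenzoic anhydride | C/C=C(/C)C(=O)OC(=O)c1c(Cl)cc(Cl)cc1Cl | intermediate (not isolated)
25 | (1S,3S,4S,6S)-1-methyl-4-[(3S)-6-methyl-3-{[(2Z)-2-methylbut-2-enoyl]oxy}hepta-1,5-dien-2-yl]-2-oxo-7-oxabicyclo[4.1.0]heptan-3-yl (2Z)-2-methylbut-2-enoate | C=C([C@H](CC=C(C)C)OC(=O)/C(C)=C\C)[C@@H]1C[C@@H]2O[C@]2(C)C(=O)[C@H]1OC(=O)/C(C)=C\C | target

**Step count and risk**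
Total steps: 11. Longest linear sequence: 10 (steps 1, 2, 4–11 from cyclopent-2-enone; step 3 is a one-step side branch).

Most likely to fail, first: step 4 (the proposed new coupling). Branch selectivity, catalyst control over the carbinol centre next to an existing stereocentre, and tolerance of the ketone and the enolisable β,γ-unsaturated aldehyde are all untested. The fallback uses known chemistry, sets out from 7 and comes back at 10. Ru-catalysed Markovnikov hydrosilylation of 7 ([Cp*Ru(MeCN)3]PF6, Et3SiH, CH2Cl2) gives the α-vinylsilane (2S,3R)-2-(TBSO)-3-[1-(triethylsilyl)ethenyl]cyclopentan-1-one F1. Iododesilylation (NIS, HFIP, 0 °C) gives the 2-iodoalkene (2S,3R)-2-(TBSO)-3-(1-iodoethenyl)cyclopentan-1-one F2. Catalytic asymmetric Nozaki–Hiyama–Kishi coupling of F2 with 9 (CrCl2/NiCl2 cat., chiral sulfonamide-oxazoline ligand, Mn, TMSCl, MeCN; mild acid work-up) gives the allylic alcohol (2S,3S)-2-(TBSO)-3-[(3S)-3-hydroxy-6-methylhepta-1,5-dien-2-yl]cyclopentan-1-one F3, with the carbinol centre set by the ligand. TESCl/imidazole then gives 10.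

Second: step 6 (ring expansion). The C2(OTBS) carbon could migrate instead of C5, the TBS group could shift to the neighbouring alkoxide, and the sulfilimine could eliminate towards the methyl group. The fallback sets out from 10 and comes back at 18, so steps 5 and 6 are both replaced. Lewis-acid-catalysed diazoethane homologation (CH3CHN2, Sc(OTf)3 cat., toluene, −78 °C; diazonium-betaine pathway in which the non-oxygenated α-carbon migrates) gives (5S,6S)-6-(TBSO)-2-methyl-5-[(3S)-6-methyl-3-(TESO)hepta-1,5-dien-2-yl]cyclohexan-1-one F4 as a C2 epimer mixture. Kinetic enolisation away from the siloxy group (LDA, TMSCl, THF, −78 °C) gives the trimethylsilyl enol ether {[(5S,6S)-6-(TBSO)-2-methyl-5-[(3S)-6-methyl-3-(TESO)hepta-1,5-dien-2-yl]cyclohex-1-en-1-yl]oxy}trimethylsilane F5. Saegusa–Ito oxidation (Pd(OAc)2, MeCN, rt) then gives 18.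

Third: step 1. Enantioselective alkynylalane addition is less secure on the five-membered enone, and the aluminium enolate must be silylated cleanly. The fallback takes its chirality from the pool, sets out from 2 (converted to alane 3 as in step 1) and comes back at 6. Alane 3 is added to purchased (S)-4-(TBSO)cyclopent-2-en-1-one F6 with an achiral catalyst (Ni(acac)2/DIBAL-H cat., Et2O, 0 °C), trans to the siloxy group. This passes through dimethylaluminium (3R,4S)-4-(TBSO)-3-[(trimethylsilyl)ethynyl]cyclopent-1-en-1-olate F7, which TBSOTf traps as the bis-silyl enol ether tert-butyl({(3R,4S)-4-(TBSO)-3-[(trimethylsilyl)ethynyl]cyclopent-1-en-1-yl}oxy)dimethylsilane F8. Rubottom oxidation (m-CPBA) gives (2S,3R,4S)-2,4-bis(TBSO)-3-[(trimethylsilyl)ethynyl]cyclopentan-1-one F9. E1cB loss of the β-siloxy group (DBU, CH2Cl2) gives (4S,5S)-5-(TBSO)-4-[(trimethylsilyl)ethynyl]cyclopent-2-en-1-one F10. Conjugate reduction with Stryker's reagent ([(Ph3P)CuH]6, toluene) gives 6, which is protodesilylated to 7 with AgNO3 as in step 2.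

**Further compounds**
F1 | step 4 | (2S,3R)-2-(TBSO)-3-[1-(triethylsilyl)ethenyl]cyclopentan-1-one | C=C([Si](CC)(CC)CC)[C@@H]1CCC(=O)[C@H]1O[Si](C)(C)C(C)(C)C
F2 | step 4 | (2S,3R)-2-(TBSO)-3-(1-iodoethenyl)cyclopentan-1-one | C=C(I)[C@@H]1CCC(=O)[C@H]1O[Si](C)(C)C(C)(C)C
F3 | step 4 | (2S,3S)-2-(TBSO)-3-[(3S)-3-hydroxy-6-methylhepta-1,5-dien-2-yl]cyclopentan-1-one | C=C([C@H](CC=C(C)C)O)[C@@H]1CCC(=O)[C@H]1O[Si](C)(C)C(C)(C)C
F4 | step 6 | (5S,6S)-6-(TBSO)-2-methyl-5-[(3S)-6-methyl-3-(TESO)hepta-1,5-dien-2-yl]cyclohexan-1-one, C2 epimers | C=C([C@H](CC=C(C)C)O[Si](CC)(CC)CC)[C@@H]1CCC(C)C(=O)[C@H]1O[Si](C)(C)C(C)(C)C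
F5 | step 6 | {[(5S,6S)-6-(TBSO)-2-methyl-5-[(3S)-6-methyl-3-(TESO)hepta-1,5-dien-2-yl]cyclohex-1-en-1-yl]oxy}trimethylsilane | C=C([C@H](CC=C(C)C)O[Si](CC)(CC)CC)[C@@H]1CCC(C)=C(O[Si](C)(C)C)[C@H]1O[Si](C)(C)C(C)(C)C
F6 | step 1 | (S)-4-(TBSO)cyclopent-2-en-1-one (purchased) | O=C1C=C[C@@H](O[Si](C)(C)C(C)(C)C)C1
F7 | step 1 | dimethylaluminium (3R,4S)-4-(TBSO)-3-[(trimethylsilyl)ethynyl]cyclopent-1-en-1-olate | C[Si](C)(C)C#C[C@@H]1[C@@H](O[Si](C)(C)C(C)(C)C)CC(O[Al](C)C)=C1
F8 | step 1 | tert-butyl({(3R,4S)-4-(TBSO)-3-[(trimethylsilyl)ethynyl]cyclopent-1-en-1-yl}oxy)dimethylsilane | C[Si](C)(C)C#C[C@@H]1[C@@H](O[Si](C)(C)C(C)(C)C)CC(O[Si](C)(C)C(C)(C)C)=C1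
F9 | step 1 | (2S,3R,4S)-2,4-bis(TBSO)-3-[(trimethylsilyl)ethynyl]cyclopentan-1-one | C[Si](C)(C)C#C[C@@H]1[C@@H](O[Si](C)(C)C(C)(C)C)CC(=O)[C@H]1O[Si](C)(C)C(C)(C)C
F10 | step 1 | (4S,5S)-5-(TBSO)-4-[(trimethylsilyl)ethynyl]cyclopent-2-en-1-one | C[Si](C)(C)C#C[C@@H]1C=CC(=O)[C@H]1O[Si](C)(C)C(C)(C)C
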